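**Retrosynthetic overview**
1. The target comes from its (2S)-5-O-TBS ether 15 by buffered fluoride desilylation.
2. The strategy rests on C2 of ring C, which carries both O1 and the cation-stabilising 2,4,6-trimethoxyphenyl ring B, and on C3–C4, an A-ring aryl ketone enol that can be masked as an exocyclic enol ether. C2–C3 is therefore cut back to the racemic 4-methylene-1,3-benzodioxine 13, and a chiral Brønsted acid turns this acetal into the chromanone by an O-to-C (Petasis–Ferrier) shift.
3. 13 comes from Petasis methylenation of the lactone carbonyl of benzodioxin-4-one 12, the silyl ether of phenol 11.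
4. The 8-prenyl group of 11 comes from a Claisen–Cope shift of the 5-O-prenyl ether 8, which places prenyl para to O5 and ortho to O1; 8 comes from 7-O-methylation and 5-O-prenylation of 5.
5. 5 comes from 2,4,6-trihydroxybenzoic acid and 2,4,6-trimethoxybenzaldehyde. Ring order: rings A and B are bought, the temporary dioxinone ring is made first, and the pyranone ring C is made last.

Key step: step 7

Assumptions on the chemistry: compounds 4–13 are racemic at the acetal carbon, which does not matter because step 7 erases that centre. The sense of induction of the chiral acid cannot be predicted for this new reaction, so the catalyst antipode that gives (2S) is to be fixed in a first screen. The aryl acetals are acid-labile and should be purified on base-washed supports.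

Step 1
Reactants: 1 2,4,6-trihydroxybenzoic acid; 2 2,4,6-trimethoxybenzaldehyde
Product: 5 rac-5,7-dihydroxy-2-(2,4,6-trimethoxyphenyl)-4H-1,3-benzodioxin-4-one, via persilylated acid 3 (not isolated), via bis(trimethylsilyl) dioxinone 4 (not isolated)
Conditions: HMDS, TMSCl (cat.), THF, 50 °C, evaporate; then 2, TMSOTf (10 mol %), CH2Cl2, −78 °C, pyridine quench; then aq. NaHCO3–THF, 0 °C
Reagents that add atoms: none
Why: Noyori-type silyl-transfer acetalisation of a silylated hydroxy acid with an aldehyde (the method used for 1,3-dioxan-4-ones) should close the dioxinone at −78 °C, where O-attack on the stabilised benzylic oxocarbenium is expected to outrun C-attack by the ring; the acid is symmetric so only one regioisomer can form, and the two remaining aryl TMS ethers hydrolyse on work-up.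

Step 2
Reactants: 5 rac-5,7-dihydroxy-2-(2,4,6-trimethoxyphenyl)-4H-1,3-benzodioxin-4-one
Product: 6 rac-5-hydroxy-7-methoxy-2-(2,4,6-trimethoxyphenyl)-4H-1,3-benzodioxin-4-one
Conditions: MeI (1.05 equiv), K2CO3 (1.1 equiv), acetone, rt
Reagents that add atoms: iodomethane, CI
Why: Williamson etherification should take place at O7 only, because the 7-OH is the more acidic, non-chelated phenol while the 5-OH is held in a hydrogen bond to the C4 carbonyl; the acetal is stable to carbonate in an aprotic solvent.

Step 3
Reactants: 6 rac-5-hydroxy-7-methoxy-2-(2,4,6-trimethoxyphenyl)-4H-1,3-benzodioxin-4-one; 7 prenyl bromide (1-bromo-3-methylbut-2-ene)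
Product: 8 rac-7-methoxy-5-(3-methylbut-2-enyloxy)-2-(2,4,6-trimethoxyphenyl)-4H-1,3-benzodioxin-4-one
Conditions: K2CO3, DMF, rt to 40 °C
Reagents that add atoms: none
Why: Williamson O-alkylation of the remaining chelated phenol with the allylic bromide is expected in a dipolar aprotic solvent, where O- is favoured over C-alkylation.

Step 4
Reactants: 8 rac-7-methoxy-5-(3-methylbut-2-enyloxy)-2-(2,4,6-trimethoxyphenyl)-4H-1,3-benzodioxin-4-one
Product: 11 rac-5-hydroxy-7-methoxy-8-(3-methylbut-2-enyl)-2-(2,4,6-trimethoxyphenyl)-4H-1,3-benzodioxin-4-one, via 6-(1,1-dimethylallyl) ortho-dienone 9 (not isolated), via 8-prenyl para-dienone 10 (not isolated)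
Conditions: Eu(fod)3 (10 mol %), CHCl3, 60 °C
Reagents that add atoms: none
Why: A lanthanide-catalysed aromatic Claisen rearrangement to C6 followed by a Cope shift to C8 and tautomerisation (the para-Claisen–Cope sequence known for 5-O-prenyl flavonoids) should deliver the normal prenyl group to the free position para to O5, since chelation between O5 and the C4 carbonyl speeds the first shift and the crowded reverse-prenyl dienone relays the allyl unit onward.

Step 5
Reactants: 11 rac-5-hydroxy-7-methoxy-8-(3-methylbut-2-enyl)-2-(2,4,6-trimethoxyphenyl)-4H-1,3-benzodioxin-4-one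
Product: 12 rac-5-(tert-butyldimethylsilyloxy)-7-methoxy-8-(3-methylbut-2-enyl)-2-(2,4,6-trimethoxyphenyl)-4H-1,3-benzodioxin-4-one
Conditions: TBSCl, imidazole, DMAP (cat.), DMF, rt to 40 °C
Reagents that add atoms: tert-butyldimethylsilyl chloride, CC(C)(C)[Si](C)(C)Cl
Why: Imidazole-mediated silylation of the phenol removes the acidic proton that would quench the titanium reagent of step 6, and the base-buffered conditions should not ionise the acetal.

Step 6
Reactants: 12 rac-5-(tert-butyldimethylsilyloxy)-7-methoxy-8-(3-methylbut-2-enyl)-2-(2,4,6-trimethoxyphenyl)-4H-1,3-benzodioxin-4-one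
Product: 13 rac-5-(tert-butyldimethylsilyloxy)-7-methoxy-4-methylene-8-(3-methylbut-2-enyl)-2-(2,4,6-trimethoxyphenyl)-4H-1,3-benzodioxine
Conditions: Cp2TiMe2 (3 equiv), toluene–THF, 70 °C, dark; basic alumina
Reagents that add atoms: dimethyltitanocene (Petasis reagent), C[Ti](C)(C1C=CC=C1)C1C=CC=C1
Why: Petasis methylenation, in which thermally formed Cp2Ti=CH2 converts a lactone carbonyl into the enol ether by [2+2]/retro-[2+2], runs without acid and should spare the acetal, the silyl ether and the trisubstituted alkene.

Step 7
Reactants: 13 rac-5-(tert-butyldimethylsilyloxy)-7-methoxy-4-methylene-8-(3-methylbut-2-enyl)-2-(2,4,6-trimethoxyphenyl)-4H-1,3-benzodioxine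
Product: 15 (2S)-5-(tert-butyldimethylsilyloxy)-7-methoxy-8-(3-methylbut-2-enyl)-2-(2,4,6-trimethoxyphenyl)chroman-4-one, via ring-opened enol aryloxycarbenium 14 (not isolated)
Conditions: confined chiral BINOL-derived imidodiphosphorimidate (IDPi) acid (5 mol %), 5 Å MS, toluene–CH2Cl2, −78 to −60 °C; Et3N quench at −78 °C
Reagents that add atoms: none
Why: Proposed new method: the confined chiral acid assists heterolysis of the C2–O3 acetal bond (C-protonation of the enol ether is reversible and unproductive), which erases the racemic acetal centre and gives the planar, trimethoxyphenyl-stabilised aryloxycarbenium 14 (O1=C2+) tethered to the A-ring ketone enol and paired with the chiral anion; the enol carbon C3 then adds to C2 and the enol proton returns to the anion, so the acid turns over and both enantiomers of 13 converge on one ion pair. The closest known reactions are the Lewis-acid Petasis–Ferrier rearrangement of 4-methylene-1,3-dioxanes to tetrahydropyranones and chiral phosphoric acid-catalysed aza-Petasis–Ferrier rearrangements of hemiaminal vinyl ethers; an enantioselective O-to-C shift on a benzodioxine has not been shown. Ring C closes by a 6-endo-trig attack on the oxocarbenium (C2=O1+ lies inside the new ring) by an enol whose C3=C4 bond is also endocyclic (6-enolendo), both favoured modes. The C2 stereocentre is set by the chiral counter-anion, which is hydrogen-bonded to the enol O–H and so delivers C3 to one face of the planar cation inside its confined pocket. The step needs C- over O-recombination, enol over prenyl-alkene (Prins) attack and no re-ionisation of the product C2–O1 bond: O-return only regenerates 13, the enol is far more nucleophilic than the trisubstituted alkene towards this weakly electrophilic cation, formation of the C4 carbonyl makes C–C closure irreversible, and low temperature, a weakly nucleophilic anion and a cold amine quench should protect the product.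

Step 8
Reactants: 15 (2S)-5-(tert-butyldimethylsilyloxy)-7-methoxy-8-(3-methylbut-2-enyl)-2-(2,4,6-trimethoxyphenyl)chroman-4-one
Product: 16 (2S)-5-hydroxy-7-methoxy-8-(3-methylbut-2-enyl)-2-(2,4,6-trimethoxyphenyl)chroman-4-one (CNP0307910.1)
Conditions: TBAF, AcOH (1:1), THF, 0 °C
Reagents that add atoms: none
Why: Fluoride cleaves the aryl silyl ether, and acetic acid buffers the phenoxide so that base-induced ring opening to the chalcone (retro-oxa-Michael), which would racemise C2, should be avoided.

**Compound list**
1 | 2,4,6-trihydroxybenzoic acid | O=C(O)c1c(O)cc(O)cc1O | starting material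
2 | 2,4,6-trimethoxybenzaldehyde | COc1cc(OC)c(C=O)c(OC)c1 | starting material
3 | trimethylsilyl 2,4,6-tris(trimethylsilyloxy)benzoate (not isolated) | C[Si](C)(C)OC(=O)c1c(O[Si](C)(C)C)cc(O[Si](C)(C)C)cc1O[Si](C)(C)C | intermediate
4 | rac-5,7-bis(trimethylsilyloxy)-2-(2,4,6-trimethoxyphenyl)-4H-1,3-benzodioxin-4-one (not isolated) | COc1cc(OC)c(C2OC(=O)c3c(O[Si](C)(C)C)cc(O[Si](C)(C)C)cc3O2)c(OC)c1 | intermediate
5 | rac-5,7-dihydroxy-2-(2,4,6-trimethoxyphenyl)-4H-1,3-benzodioxin-4-one | COc1cc(OC)c(C2OC(=O)c3c(O)cc(O)cc3O2)c(OC)c1 | intermediate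
6 | rac-5-hydroxy-7-methoxy-2-(2,4,6-trimethoxyphenyl)-4H-1,3-benzodioxin-4-one | COc1cc(OC)c(C2OC(=O)c3c(O)cc(OC)cc3O2)c(OC)c1 | intermediate
7 | prenyl bromide (1-bromo-3-methylbut-2-ene) | CC(C)=CCBr | starting material
8 | rac-7-methoxy-5-(3-methylbut-2-enyloxy)-2-(2,4,6-trimethoxyphenyl)-4H-1,3-benzodioxin-4-one | COc1cc(OC)c(C2OC(=O)c3c(OCC=C(C)C)cc(OC)cc3O2)c(OC)c1 | intermediate
9 | 7-methoxy-6-(2-methylbut-3-en-2-yl)-2-(2,4,6-trimethoxyphenyl)-6H-1,3-benzodioxine-4,5-dione, ortho-dienone, mixture of stereoisomers (not isolated) | COC1=CC2=C(C(=O)OC(c3c(OC)cc(OC)cc3OC)O2)C(=O)C1C(C)(C)C=C | intermediate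
10 | 7-methoxy-8-(3-methylbut-2-enyl)-2-(2,4,6-trimethoxyphenyl)-8H-1,3-benzodioxine-4,5-dione, para-dienone, mixture of stereoisomers (not isolated) | COC1=CC(=O)C2=C(OC(c3c(OC)cc(OC)cc3OC)OC2=O)C1CC=C(C)C | intermediate
11 | rac-5-hydroxy-7-methoxy-8-(3-methylbut-2-enyl)-2-(2,4,6-trimethoxyphenyl)-4H-1,3-benzodioxin-4-one | COc1cc(OC)c(C2OC(=O)c3c(O)cc(OC)c(CC=C(C)C)c3O2)c(OC)c1 | intermediate
12 | rac-5-(tert-butyldimethylsilyloxy)-7-methoxy-8-(3-methylbut-2-enyl)-2-(2,4,6-trimethoxyphenyl)-4H-1,3-benzodioxin-4-one | COc1cc(OC)c(C2OC(=O)c3c(O[Si](C)(C)C(C)(C)C)cc(OC)c(CC=C(C)C)c3O2)c(OC)c1 | intermediate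
13 | rac-5-(tert-butyldimethylsilyloxy)-7-methoxy-4-methylene-8-(3-methylbut-2-enyl)-2-(2,4,6-trimethoxyphenyl)-4H-1,3-benzodioxine | C=C1OC(c2c(OC)cc(OC)cc2OC)Oc2c(CC=C(C)C)c(OC)cc(O[Si](C)(C)C(C)(C)C)c21 | intermediate
14 | ring-opened aryloxycarbenium with free A-ring ketone enol, cation of the ion pair with the chiral catalyst anion (not isolated) | C=C(O)c1c(O[Si](C)(C)C(C)(C)C)cc(OC)c(CC=C(C)C)c1[O+]=Cc1c(OC)cc(OC)cc1OC | intermediate
15 | (2S)-5-(tert-butyldimethylsilyloxy)-7-methoxy-8-(3-methylbut-2-enyl)-2-(2,4,6-trimethoxyphenyl)chroman-4-one | COc1cc(OC)c([C@@H]2CC(=O)c3c(O[Si](C)(C)C(C)(C)C)cc(OC)c(CC=C(C)C)c3O2)c(OC)c1 | intermediate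
16 | (2S)-5-hydroxy-7-methoxy-8-(3-methylbut-2-enyl)-2-(2,4,6-trimethoxyphenyl)chroman-4-one | COc1cc(OC)c([C@@H]2CC(=O)c3c(O)cc(OC)c(CC=C(C)C)c3O2)c(OC)c1 | target

**Step count**
Total steps: 8. Longest linear sequence: 8 steps, from 2,4,6-trihydroxybenzoic acid.

**Steps most likely to fail**

Step 7. The counter-anion may fail to distinguish the two faces of the planar cation, and the product may lose enantiopurity by re-ionisation of its benzylic C2–O1 bond or by reversible ring opening. Adventitious water could also intercept the cation and cleave the acetal. The fallback sets out from 13 and uses known chemistry. A Lewis-acid Petasis–Ferrier rearrangement with Me2AlCl in CH2Cl2 at −78 °C should give the racemic 5-O-TBS flavanone F1. This would then be resolved kinetically by Noyori–Ikariya transfer hydrogenation (Ru–TsDPEN, HCO2H–Et3N), with the catalyst antipode chosen so that the (2R) ketone is reduced faster to the (2R,4R)-cis-flavan-4-ol TBS ether F2. The unreacted (2S) ketone is separated and is compound 15, where the route is rejoined.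

Step 4. The ortho-dienone may tautomerise before the Cope shift, which would leave a reverse-prenyl group at C6, or the Lewis acid may strip the allyl ether or ionise the acetal. The fallback sets out from 6 and replaces the sigmatropic relay by a cross-coupling. Silylation with TBSCl and imidazole should give the 5-O-TBS-7-methoxy benzodioxinone F3. NIS in MeCN is expected to iodinate C8, para to the silyloxy group, because C6 is screened by the bulky silyl ether, to give the 8-iodo benzodioxinone F4. Suzuki–Miyaura coupling of F4 with prenylboronic acid pinacol ester (Pd(OAc)2, a dialkylbiarylphosphine ligand chosen for linear selectivity, K3PO4, THF) should give 12, where the route is rejoined.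

Step 1. The electron-rich A ring may attack the benzylic oxocarbenium at carbon (Friedel–Crafts benzylation) instead of closing the O,O-acetal, or the weakly nucleophilic aryl silyl ether may fail to close the ring. The fallback sets out from 1 and 2 and moves from kinetic silyl transfer to equilibrium acetal exchange. Aldehyde 2 is converted with HC(OMe)3 and catalytic PPTS in MeOH into the 2,4,6-trimethoxybenzaldehyde dimethyl acetal F5. F5 is then exchanged with free acid 1 under PPTS catalysis in toluene–DME over 5 Å sieves at rt, with methanol removed by the sieves, to give 5, where the route is rejoined.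

**Further compounds**
F1 | step 7 | rac-5-(tert-butyldimethylsilyloxy)-7-methoxy-8-(3-methylbut-2-enyl)-2-(2,4,6-trimethoxyphenyl)chroman-4-one | COc1cc(OC)c(C2CC(=O)c3c(O[Si](C)(C)C(C)(C)C)cc(OC)c(CC=C(C)C)c3O2)c(OC)c1
F2 | step 7 | (2R,4R)-5-(tert-butyldimethylsilyloxy)-7-methoxy-8-(3-methylbut-2-enyl)-2-(2,4,6-trimethoxyphenyl)chroman-4-ol | COc1cc(OC)c([C@H]2C[C@@H](O)c3c(O[Si](C)(C)C(C)(C)C)cc(OC)c(CC=C(C)C)c3O2)c(OC)c1
F3 | step 4 | rac-5-(tert-butyldimethylsilyloxy)-7-methoxy-2-(2,4,6-trimethoxyphenyl)-4H-1,3-benzodioxin-4-one | COc1cc(OC)c(C2OC(=O)c3c(O[Si](C)(C)C(C)(C)C)cc(OC)cc3O2)c(OC)c1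
F4 | step 4 | rac-5-(tert-butyldimethylsilyloxy)-8-iodo-7-methoxy-2-(2,4,6-trimethoxyphenyl)-4H-1,3-benzodioxin-4-one | COc1cc(OC)c(C2OC(=O)c3c(O[Si](C)(C)C(C)(C)C)cc(OC)c(I)c3O2)c(OC)c1
F5 | step 1 | 2-(dimethoxymethyl)-1,3,5-trimethoxybenzene (2,4,6-trimethoxybenzaldehyde dimethyl acetal) | COC(OC)c1c(OC)cc(OC)cc1OC
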